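**Plan**

Retrosynthesis: after removal of the two ring B silyl ethers, ring A is cut at C4a–C5 and C8–C8a, giving a C2-arylated dihydropyranone (ring C carrying ring B) and a four-carbon diene for C5–C8; the pyranone is then cut at C2–C3 and O1–C8a, and the diene at its two prenyl–carbon bonds.
Enabling feature: ring A is a hexasubstituted benzene in which oxygen-bearing carbons (C5, C7, C8a) alternate with carbon-bearing ones (C4a, C6, C8). C4a=C8a can therefore be the enone alkene of a 5-sulfinyl-2,3-dihydropyran-4-one, and C5–C8 the bis-silyl dienol ether of a 2,4-diprenylated 3-oxo ester.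
Forward order: ring C is built first on the ring B aldehyde by asymmetric hetero-Diels–Alder reaction and armed as a vinyl sulfoxide; the diene is made in parallel from methyl acetoacetate and prenyl bromide; ring A is closed last by benzannulation, followed by desilylation.
Stereochemistry: the only stereocentre, C2 (S), is set by the (S)-BINOL–Ti(OiPr)4 catalyst in the hetero-Diels–Alder step and is a spectator afterwards.

Key step: step 9

Assumption: the (S)-BINOL–Ti(OiPr)4 catalyst is taken to direct the silyl enol ether to the Si face of the aryl aldehyde, the facial sense it shows in allylation and Mukaiyama aldol reactions of aryl aldehydes; should the opposite sense be found, (R)-BINOL would be used with no other change.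
Remark: flavanone numbering (O1, C2, C3, C4, C4a, C5 to C8, C8a) is used for ring positions; where a monocyclic pyranone is named, its own numbering (C5=C6 is the future C4a=C8a) is used.

**Route**

Step 1
Reactants: 1 3,5-dihydroxybenzaldehyde
Product: 2 3,5-bis(tert-butyldimethylsilyloxy)benzaldehyde
Conditions: TBSCl (2.4 equiv), imidazole, DMF, 25 °C
Reagents that add atoms: tert-butyldimethylsilyl chloride, CC(C)(C)[Si](C)(C)Cl
Why: Imidazole-promoted O-silylation of phenols is routine and leaves the aldehyde untouched; no stereocentre is formed.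

Step 2
Reactants: 2 3,5-bis(tert-butyldimethylsilyloxy)benzaldehyde; 3 (E)-1-methoxy-3-(trimethylsilyloxy)buta-1,3-diene
Product: 5 (2S)-2-[3,5-bis(tert-butyldimethylsilyloxy)phenyl]-2,3-dihydropyran-4-one, via silylated aldol adduct 4 (not isolated)
Conditions: (S)-BINOL (20 mol %), Ti(OiPr)4 (10 mol %), 4 Å molecular sieves, Et2O, −20 °C; then CF3CO2H, CH2Cl2, 0 °C; aqueous work-up
Reagents that add atoms: none
Why: Catalytic asymmetric hetero-Diels–Alder reaction in its stepwise Mukaiyama aldol–cyclisation form: the (S)-BINOL–Ti(OiPr)4 complex binds the aldehyde and shields its Re face, so the silyl enol ether terminus of 3 adds to the Si face and fixes C2 as S, after which CF3CO2H closes the ring by conjugate addition of the freed hydroxyl and loss of methanol.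

Step 3
Reactants: 5 (2S)-2-[3,5-bis(tert-butyldimethylsilyloxy)phenyl]-2,3-dihydropyran-4-one
Product: 7 (2S)-2-[3,5-bis(tert-butyldimethylsilyloxy)phenyl]-5-(phenylsulfanyl)-2,3-dihydropyran-4-one, via chloro sulfide adduct 6 (not isolated)
Conditions: PhSH, N-chlorosuccinimide, CH2Cl2, 0 °C; then 5, −78 → 0 °C; then Et3N, 0 → 25 °C
Reagents that add atoms: thiophenol, Sc1ccccc1 (delivered as benzenesulfenyl chloride, ClSc1ccccc1, formed in the flask with N-chlorosuccinimide, O=C1CCC(=O)N1Cl)
Why: Electrophilic α-sulfenylation of a vinylogous ester by addition–elimination: PhSCl adds across the enol ether-like pyranone C5=C6 bond with sulfur at the nucleophilic C5, and Et3N then removes the doubly activated H5 to expel chloride and restore the enone, C2 not being touched.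

Step 4
Reactants: 7 (2S)-2-[3,5-bis(tert-butyldimethylsilyloxy)phenyl]-5-(phenylsulfanyl)-2,3-dihydropyran-4-one
Product: 8 (2S)-2-[3,5-bis(tert-butyldimethylsilyloxy)phenyl]-5-(phenylsulfinyl)-2,3-dihydropyran-4-one (both sulfur epimers)
Conditions: mCPBA (1.0 equiv), CH2Cl2, −78 → −40 °C
Reagents that add atoms: 3-chloroperoxybenzoic acid, OOC(=O)c1cccc(Cl)c1
Why: Sulfide-to-sulfoxide oxidation with one equivalent of peracid at low temperature is faster than any reaction of the electron-poor enone or the aryl silyl ethers; the new sulfur stereocentre is left uncontrolled because sulfur is expelled in step 9.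

Step 5
Reactants: 9 methyl acetoacetate; 10 prenyl bromide (1-bromo-3-methylbut-2-ene)
Product: 11 methyl 2-acetyl-5-methylhex-4-enoate (racemic)
Conditions: K2CO3 (1 equiv), 9 (2 equiv), acetone, reflux
Reagents that add atoms: none
Why: Acetoacetic ester alkylation: the enolate of 9 is C-alkylated by the allylic bromide in an SN2 reaction, an excess of 9 keeps dialkylation low, and the racemic centre formed is removed again in step 7.

Step 6
Reactants: 11 methyl 2-acetyl-5-methylhex-4-enoate; 10 prenyl bromide
Product: 13 methyl 7-methyl-2-(3-methylbut-2-enyl)-3-oxooct-6-enoate (racemic), via sodium lithium dianion 12 (not isolated)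
Conditions: NaH, THF, 0 °C; n-BuLi, 0 °C; then 10, 0 → 25 °C; cold 1 M HCl
Reagents that add atoms: none
Why: β-Keto ester dianion alkylation: the second, more basic carbanion at the methyl ketone terminus reacts with the allylic bromide far faster than the stabilised α-enolate, so the second prenyl group enters at the γ-carbon.

Step 7
Reactants: 13 methyl 7-methyl-2-(3-methylbut-2-enyl)-3-oxooct-6-enoate
Product: 14 methyl 7-methyl-2-(3-methylbut-2-enyl)-3-(trimethylsilyloxy)octa-2,6-dienoate (C2=C3 geometry not fixed)
Conditions: TMSCl, Et3N, toluene, 25 °C; filtration under argon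
Reagents that add atoms: chlorotrimethylsilane, C[Si](C)(C)Cl
Why: Soft enolisation and O-silylation of a β-keto ester with TMSCl and Et3N gives the conjugated β-silyloxy enoate, the standard first stage of a 1,3-bis(silyloxy)diene synthesis; alkene geometry is irrelevant.

Step 8
Reactants: 14 methyl 7-methyl-2-(3-methylbut-2-enyl)-3-(trimethylsilyloxy)octa-2,6-dienoate
Product: 16 1-methoxy-1,3-bis(trimethylsilyloxy)-2,4-bis(3-methylbut-2-enyl)buta-1,3-diene (alkene geometry not fixed), via lithium dienolate 15 (not isolated)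
Conditions: LiN(iPr)2, THF, −78 °C; then TMSCl, −78 → 20 °C; pentane, filtration under argon, used crude
Reagents that add atoms: chlorotrimethylsilane, C[Si](C)(C)Cl
Why: Kinetic γ-deprotonation of the β-silyloxy enoate with LiN(iPr)2 gives the extended ester enolate, which TMSCl traps on oxygen as the silyl ketene acetal, the standard second stage of a 1,3-bis(silyloxy)diene synthesis.

Step 9
Reactants: 8 (2S)-2-[3,5-bis(tert-butyldimethylsilyloxy)phenyl]-5-(phenylsulfinyl)-2,3-dihydropyran-4-one; 16 1-methoxy-1,3-bis(trimethylsilyloxy)-2,4-bis(3-methylbut-2-enyl)buta-1,3-diene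
Product: 19 (2S)-2-[3,5-bis(tert-butyldimethylsilyloxy)phenyl]-5,7-dihydroxy-6,8-bis(3-methylbut-2-enyl)chroman-4-one, via sulfinyl cycloadduct 17 (not isolated), via 7-O-trimethylsilyl flavanone 18 (not isolated)
Conditions: 16 (2.5 equiv), degassed toluene, 25 → 60 °C, then 110 °C; then 0.5 M aq HCl, THF, 0 °C
Reagents that add atoms: none
Why: Proposed new method: the electron-rich diene 16 should add to the acceptor-substituted C4a=C8a alkene of 8 by an asynchronous [4+2] cycloaddition (at the stepwise limit a Mukaiyama–Michael addition followed by attack of the α-sulfinyl enolate on the silyl carboxonium carbon) to give 17, in which the sulfinyl group and H8a are cis because the addition is suprafacial; thermal syn-elimination of PhSOH then forms C4a=C8a, the mixed ketal at C5 loses MeOSiMe3 to give a cyclohexadienone, and tautomerisation aromatises ring A to 18, whose aryl trimethylsilyl ether is hydrolysed on work-up. The closest known chemistry is the Diels–Alder benzannulation of 1,1,3-trioxygenated butadienes with halo- or sulfinyl-substituted quinones and enones followed by elimination, which has not been run on a 5-sulfinyl-2,3-dihydropyran-4-one or with a 2,4-dialkylated diene. Ring A closes by [4+2] cycloaddition (6-exo-trig closure in the stepwise limit), forming C8–C8a and C4a–C5. No stereocentre survives from this step, since the sp3 centres of 17 are erased on aromatisation, and C2 is remote from the reacting alkene and meets no base that could open the pyranone ring. The selectivity required is regiochemical (the CH terminus of 16 to C8a, its ketene acetal carbon to C4a) and is secured by polarity matching between the most nucleophilic diene terminus and the β-carbon of the sulfinyl enone, while the neutral medium disfavours β-elimination of O1 from any Michael-type intermediate.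

Step 10
Reactants: 19 (2S)-2-[3,5-bis(tert-butyldimethylsilyloxy)phenyl]-5,7-dihydroxy-6,8-bis(3-methylbut-2-enyl)chroman-4-one
Product: 20 (2S)-2-(3,5-dihydroxyphenyl)-5,7-dihydroxy-6,8-bis(3-methylbut-2-enyl)chroman-4-one (CID26213315)
Conditions: HF·pyridine, pyridine, THF, 0 → 25 °C
Reagents that add atoms: none
Why: Fluoride cleavage of aryl silyl ethers with pyridine-buffered HF is fast and, being non-basic, should not trigger the retro-oxa-Michael ring opening that would racemise C2, nor affect the prenyl alkenes.

**Compound list**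

1 | 3,5-dihydroxybenzaldehyde | O=Cc1cc(O)cc(O)c1 | starting material
2 | 3,5-bis(tert-butyldimethylsilyloxy)benzaldehyde | O=Cc1cc(O[Si](C)(C)C(C)(C)C)cc(O[Si](C)(C)C(C)(C)C)c1 | intermediate
3 | (E)-1-methoxy-3-(trimethylsilyloxy)buta-1,3-diene | CO/C=C/C(=C)O[Si](C)(C)C | starting material
4 | (1E,5S)-5-[3,5-bis(tert-butyldimethylsilyloxy)phenyl]-1-methoxy-5-(trimethylsilyloxy)pent-1-en-3-one (not isolated) | CO/C=C/C(=O)C[C@H](O[Si](C)(C)C)c1cc(O[Si](C)(C)C(C)(C)C)cc(O[Si](C)(C)C(C)(C)C)c1 | intermediate
5 | (2S)-2-[3,5-bis(tert-butyldimethylsilyloxy)phenyl]-2,3-dihydropyran-4-one | O=C1C[C@@H](c2cc(O[Si](C)(C)C(C)(C)C)cc(O[Si](C)(C)C(C)(C)C)c2)OC=C1 | intermediate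
6 | (2S)-2-[3,5-bis(tert-butyldimethylsilyloxy)phenyl]-6-chloro-5-(phenylsulfanyl)oxan-4-one, configuration at C5 and C6 not defined (not isolated) | O=C1C[C@@H](c2cc(O[Si](C)(C)C(C)(C)C)cc(O[Si](C)(C)C(C)(C)C)c2)OC(Cl)C1Sc1ccccc1 | intermediate
7 | (2S)-2-[3,5-bis(tert-butyldimethylsilyloxy)phenyl]-5-(phenylsulfanyl)-2,3-dihydropyran-4-one | O=C1C[C@@H](c2cc(O[Si](C)(C)C(C)(C)C)cc(O[Si](C)(C)C(C)(C)C)c2)OC=C1Sc1ccccc1 | intermediate
8 | (2S)-2-[3,5-bis(tert-butyldimethylsilyloxy)phenyl]-5-(phenylsulfinyl)-2,3-dihydropyran-4-one, both sulfur epimers | O=C1C[C@@H](c2cc(O[Si](C)(C)C(C)(C)C)cc(O[Si](C)(C)C(C)(C)C)c2)OC=C1S(=O)c1ccccc1 | intermediate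
9 | methyl acetoacetate (methyl 3-oxobutanoate) | COC(=O)CC(C)=O | starting material
10 | prenyl bromide (1-bromo-3-methylbut-2-ene) | CC(C)=CCBr | starting material
11 | methyl 2-acetyl-5-methylhex-4-enoate, racemic | COC(=O)C(CC=C(C)C)C(C)=O | intermediate
12 | sodium lithium 1-methoxy-2-(3-methylbut-2-enyl)buta-1,3-diene-1,3-diolate (not isolated) | COC([O-])=C(CC=C(C)C)C([O-])=C.[Na+].[Li+] | intermediate
13 | methyl 7-methyl-2-(3-methylbut-2-enyl)-3-oxooct-6-enoate, racemic | COC(=O)C(CC=C(C)C)C(=O)CCC=C(C)C | intermediate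
14 | methyl 7-methyl-2-(3-methylbut-2-enyl)-3-(trimethylsilyloxy)octa-2,6-dienoate, C2=C3 geometry not fixed | COC(=O)C(CC=C(C)C)=C(CCC=C(C)C)O[Si](C)(C)C | intermediate
15 | lithium 1-methoxy-7-methyl-2-(3-methylbut-2-enyl)-3-(trimethylsilyloxy)octa-1,3,6-trien-1-olate (not isolated) | COC([O-])=C(CC=C(C)C)C(O[Si](C)(C)C)=CCC=C(C)C.[Li+] | intermediate
16 | 1-methoxy-1,3-bis(trimethylsilyloxy)-2,4-bis(3-methylbut-2-enyl)buta-1,3-diene, alkene geometry not fixed | COC(O[Si](C)(C)C)=C(CC=C(C)C)C(O[Si](C)(C)C)=CCC=C(C)C | intermediate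
17 | (2S)-2-[3,5-bis(tert-butyldimethylsilyloxy)phenyl]-5-methoxy-6,8-bis(3-methylbut-2-enyl)-4a-(phenylsulfinyl)-5,7-bis(trimethylsilyloxy)-2,3,4a,5,8,8a-hexahydrochromen-4-one, mixture of diastereomers at C4a, C5, C8, C8a and sulfur (not isolated) | O=C1C[C@@H](c3cc(O[Si](C)(C)C(C)(C)C)cc(O[Si](C)(C)C(C)(C)C)c3)OC2C(CC=C(C)C)C(O[Si](C)(C)C)=C(CC=C(C)C)C(OC)(O[Si](C)(C)C)C12S(=O)c1ccccc1 | intermediate
18 | (2S)-2-[3,5-bis(tert-butyldimethylsilyloxy)phenyl]-5-hydroxy-6,8-bis(3-methylbut-2-enyl)-7-(trimethylsilyloxy)chroman-4-one (not isolated) | CC(C)=CCc1c(O[Si](C)(C)C)c(CC=C(C)C)c2c(c1O)C(=O)C[C@@H](c1cc(O[Si](C)(C)C(C)(C)C)cc(O[Si](C)(C)C(C)(C)C)c1)O2 | intermediate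
19 | (2S)-2-[3,5-bis(tert-butyldimethylsilyloxy)phenyl]-5,7-dihydroxy-6,8-bis(3-methylbut-2-enyl)chroman-4-one | CC(C)=CCc1c(O)c(CC=C(C)C)c2c(c1O)C(=O)C[C@@H](c1cc(O[Si](C)(C)C(C)(C)C)cc(O[Si](C)(C)C(C)(C)C)c1)O2 | intermediate
20 | (2S)-2-(3,5-dihydroxyphenyl)-5,7-dihydroxy-6,8-bis(3-methylbut-2-enyl)chroman-4-one | CC(C)=CCc1c(O)c(CC=C(C)C)c2c(c1O)C(=O)C[C@@H](c1cc(O)cc(O)c1)O2 | target

**Count and risks**

Total step count: 10 steps.
Longest linear sequence: 6 steps (steps 1, 2, 3, 4, 9, 10; the diene branch, steps 5, 6, 7, 8, 9, 10, is equally long).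

Steps most likely to fail:

1. Step 9. The hindered, fully substituted diene may form only the first C–C bond, after which the Michael-type intermediate expels O1 by β-elimination and the pyranone ring opens. Alternatively the diene may decompose before it engages the trisubstituted alkene, and the sulfenic acid released may add to the prenyl alkenes. The fallback uses known chemistry, sets out from 10 and returns at 20; it takes ring A from a preformed phloroglucinol and sets C2 by catalytic asymmetric arylation. Commercial 2,4,6-trihydroxyacetophenone is C-prenylated twice with 10 (DBU, THF) to give 1-[2,4,6-trihydroxy-3,5-bis(3-methylbut-2-enyl)phenyl]ethanone F1. The unchelated para hydroxyl is silylated (TBSCl, imidazole, DMF) to give 1-[4-(tert-butyldimethylsilyloxy)-2,6-dihydroxy-3,5-bis(3-methylbut-2-enyl)phenyl]ethanone F2. Condensation with N,N-dimethylformamide dimethyl acetal (toluene, 80 °C) gives the enaminone (E)-1-[4-(tert-butyldimethylsilyloxy)-2,6-dihydroxy-3,5-bis(3-methylbut-2-enyl)phenyl]-3-(dimethylamino)prop-2-en-1-one F3. Brief acid treatment cyclises it with loss of dimethylamine to 7-(tert-butyldimethylsilyloxy)-5-hydroxy-6,8-bis(3-methylbut-2-enyl)chromen-4-one F4. A Hayashi–Miyaura asymmetric 1,4-addition of commercial 3,5-bis(tert-butyldimethylsilyloxy)phenylboronic acid follows ([Rh(OH)(cod)]2, an electron-poor atropisomeric bisphosphine in the antipode that gives 2S, base-free aqueous toluene). It should give (2S)-2-[3,5-bis(tert-butyldimethylsilyloxy)phenyl]-7-(tert-butyldimethylsilyloxy)-5-hydroxy-6,8-bis(3-methylbut-2-enyl)chroman-4-one F5. HF·pyridine as in step 10 then removes all three silyl groups to reach 20.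

2. Step 3. The sulfenyl chloride may attack the electron-rich ring B positions or the C3 enol instead of pyranone C5, and the α-chloro ether intermediate may be hydrolysed with ring opening before the base-induced elimination takes place. The fallback sets out from 5 and returns at 7, replacing electrophilic sulfenylation by halogenation and cross-coupling. α-Iodination of the enone (I2, pyridine, CH2Cl2, 25 °C) gives (2S)-2-[3,5-bis(tert-butyldimethylsilyloxy)phenyl]-5-iodo-2,3-dihydropyran-4-one F6. C–S cross-coupling of this vinyl iodide with thiophenol (Pd2(dba)3, Xantphos, iPr2NEt, 1,4-dioxane, 90 °C) then gives 7.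

3. Step 8. γ-Deprotonation of the tetrasubstituted enol ether may be incomplete, silylation may occur on the γ-carbon instead of on oxygen, and the ketene acetal may hydrolyse during isolation. The fallback sets out from 13 and returns at 16, dispensing with the strong base and the lithium dienolate. Both oxygens are silylated in one pot under soft enolisation (TMSOTf 2.2 equiv, Et3N 2.5 equiv, Et2O, 0 °C). Silylation of the ester carbonyl of the first-formed β-silyloxy enoate acidifies the γ-hydrogen enough for the amine to remove it. The ethereal solution of 16 is used directly after filtration, and no new compound is made on this path (F0).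

Further compounds
F1 | step 9 | 1-[2,4,6-trihydroxy-3,5-bis(3-methylbut-2-enyl)phenyl]ethanone | CC(=O)c1c(O)c(CC=C(C)C)c(O)c(CC=C(C)C)c1O
F2 | step 9 | 1-[4-(tert-butyldimethylsilyloxy)-2,6-dihydroxy-3,5-bis(3-methylbut-2-enyl)phenyl]ethanone | CC(=O)c1c(O)c(CC=C(C)C)c(O[Si](C)(C)C(C)(C)C)c(CC=C(C)C)c1O
F3 | step 9 | (E)-1-[4-(tert-butyldimethylsilyloxy)-2,6-dihydroxy-3,5-bis(3-methylbut-2-enyl)phenyl]-3-(dimethylamino)prop-2-en-1-one | CN(C)/C=C/C(=O)c1c(O)c(CC=C(C)C)c(O[Si](C)(C)C(C)(C)C)c(CC=C(C)C)c1O
F4 | step 9 | 7-(tert-butyldimethylsilyloxy)-5-hydroxy-6,8-bis(3-methylbut-2-enyl)chromen-4-one | O=c1ccoc2c(CC=C(C)C)c(O[Si](C)(C)C(C)(C)C)c(CC=C(C)C)c(O)c12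
F5 | step 9 | (2S)-2-[3,5-bis(tert-butyldimethylsilyloxy)phenyl]-7-(tert-butyldimethylsilyloxy)-5-hydroxy-6,8-bis(3-methylbut-2-enyl)chroman-4-one | CC(C)=CCc1c(O[Si](C)(C)C(C)(C)C)c(CC=C(C)C)c2c(c1O)C(=O)C[C@@H](c1cc(O[Si](C)(C)C(C)(C)C)cc(O[Si](C)(C)C(C)(C)C)c1)O2
F6 | step 3 | (2S)-2-[3,5-bis(tert-butyldimethylsilyloxy)phenyl]-5-iodo-2,3-dihydropyran-4-one | O=C1C[C@@H](c2cc(O[Si](C)(C)C(C)(C)C)cc(O[Si](C)(C)C(C)(C)C)c2)OC=C1I
F0 | step 8 | none | none
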